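**Retrosynthetic overview**
- The target is cut at C11'=C12' (Wittig) into an (R)-ε-C15 triphenylphosphonium salt and (5R,6S)-5,6-epoxy-β-apo-12'-carotenal (C25).
- The epoxy aldehyde comes from a catalyst-controlled, site- and face-selective epoxidation (C–O bond formation) of β-apo-12'-carotenal. This is done before the ε ring, whose trisubstituted alkene would compete, is attached; it sets C5 and C6.
- The C25 aldehyde comes from a β-C15 phosphonium salt (from vinyl-β-ionol) and the C10 dialdehyde (Wittig at C11=C12).
- The ε-C15 salt comes from vinyl-α-ionol, which comes from (R)-α-ionone, obtained by resolving cheap racemic α-ionone (source of C6').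
- Ring order: both cyclohexene rings are bought preformed in the ionone-derived building blocks. The only ring made is the oxirane, formed before the final C15 + C25 coupling.

Assumption: racemic α-ionone, vinyl-β-ionol and 2,7-dimethylocta-2,4,6-trienedial are bought as bulk fragrance and carotenoid intermediates, and the known chiral ketone catalyst of step 6 (four steps from glucose and p-toluidine) is not counted as a step.

Catalyst of step 6: the Shi-type glucose-derived ketone, a pyranos-3-ulose carrying a 4,5-O-isopropylidene acetal and an N-(4-methylphenyl)oxazolidin-2-one spiro-fused at the anomeric carbon. SMILES (hand of the ketone not drawn): Cc1ccc(cc1)N1CC2(OC1=O)OCC3OC(C)(C)OC3C2=O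

**Route**

Step 1
Reactants: 1 (±)-α-ionone
Product: 2 (R)-(+)-α-ionone
Conditions: preparative chiral SFC, cellulose tris(3,5-dimethylphenylcarbamate) column, CO2/iPrOH 97:3, 35 °C; dextrorotatory fraction collected, >99% ee
Reagents that add atoms: none
Why: Resolution of a racemate by chromatography on a chiral stationary phase; no bond is made, the ring stereocentre (R, the dextrorotatory enantiomer) is selected rather than set, and the 50% ceiling is acceptable because 1 costs almost nothing.

Step 2
Reactants: 2 (R)-(+)-α-ionone
Product: 4 (6R)-vinyl-α-ionol as a 1:1 mixture of carbinol epimers, via bromomagnesium alkoxide 3 (not isolated)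
Conditions: CH2=CHMgBr (1.3 equiv), THF, −20 → 0 °C; sat. aq NH4Cl
Reagents that add atoms: vinylmagnesium bromide, C=C[Mg]Br
Why: Grignard 1,2-addition of a hard vinyl nucleophile to the enone carbonyl at low temperature; the new carbinol centre forms as both epimers, which is irrelevant because it is destroyed in step 3, and the ring stereocentre is not touched.

Step 3
Reactants: 4 (6R)-vinyl-α-ionol
Product: 5 ε-C15 Wittig salt, [(2E,4E)-3-methyl-5-[(1R)-2,6,6-trimethylcyclohex-2-en-1-yl]penta-2,4-dien-1-yl]triphenylphosphonium bromide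
Conditions: PPh3·HBr (1.05 equiv), MeOH, 0 → 20 °C, 16 h, dark; crystallised from EtOAc/Et2O
Reagents that add atoms: triphenylphosphine hydrobromide, [Br-].[PH+](c1ccccc1)(c1ccccc1)c1ccccc1
Why: Acid-promoted SN1-type allylic transposition (the standard vinyl-ionol to C15 Wittig salt reaction), in which HBr ionises the tertiary allylic alcohol to a pentadienyl cation and PPh3 adds at the unhindered terminus to give the conjugated 2E,4E salt; the ring stereocentre lies outside the cation and stays R under these mild conditions.

Step 4
Reactants: 6 vinyl-β-ionol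
Product: 7 β-C15 Wittig salt, [(2E,4E)-3-methyl-5-(2,6,6-trimethylcyclohex-1-en-1-yl)penta-2,4-dien-1-yl]triphenylphosphonium bromide
Conditions: PPh3·HBr (1.05 equiv), MeOH, 0 → 20 °C, 16 h; crystallised from EtOAc
Reagents that add atoms: triphenylphosphine hydrobromide, [Br-].[PH+](c1ccccc1)(c1ccccc1)c1ccccc1
Why: The same allylic transposition and phosphonium salt formation as in step 3, here on the achiral β series where it is a long-established bulk reaction; no stereocentre is involved.

Step 5
Reactants: 7 β-C15 Wittig salt; 8 C10 dialdehyde (2E,4E,6E)-2,7-dimethylocta-2,4,6-trienedial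
Product: 11 12'-apo-β-caroten-12'-al (all-E C25 aldehyde), via β-C15 ylide 9 (not isolated), via 11Z-C25 aldehyde 10 (not isolated)
Conditions: 8 (3 equiv), NaOMe (1.05 equiv), CH2Cl2/MeOH, −10 → 20 °C, slow addition of 7; then n-heptane, reflux, 2 h; crystallisation
Reagents that add atoms: none
Why: Wittig olefination of one aldehyde group of the symmetric dialdehyde (kept in excess to suppress double olefination) by the semi-stabilised allylic ylide; the new 11,12 bond forms as an E/Z mixture whose hindered 11Z part is equilibrated thermally to all-E, and no stereocentre is involved.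

Step 6
Reactants: 11 12'-apo-β-caroten-12'-al
Product: 12 (5R,6S)-5,6-epoxy-5,6-dihydro-12'-apo-β-caroten-12'-al
Conditions: chiral ketone catalyst (0.3 equiv, whichever enantiomer leads to the 5R,6S epoxide), KHSO5 (1.5 equiv, as 2KHSO5·KHSO4·K2SO4, added over 3 h), K2CO3, Bu4NHSO4 (5 mol%), DME/DMM 3:1 and aq K2CO3–AcOH buffer (pH 8), −10 → 0 °C, Ar, dark; chromatography on neutral Al2O3
Reagents that add atoms: potassium peroxymonosulfate (KHSO5), [K+].[O-]S(=O)(=O)OO
Why: Proposed new method: a chiral-dioxirane (Shi-type) epoxidation applied for the first time to a carotenoid polyene, with the catalyst choosing both the site and the face of the hindered tetrasubstituted 5,6-alkene; the dioxirane formed in situ from the ketone and KHSO5 is an electrophilic, concerted O-donor, so it attacks the only electron-rich C=C (the ring 5,6 bond, tetraalkyl-like because it is twisted about C6–C7 out of conjugation, whereas the six chain C=C are deactivated by the conjugated CHO), and in the spiro transition state the C7=C8 π-substituent lies over the N-aryl oxazolidinone while the bulky C1 gem-dimethyl side points away, which is predicted to deliver oxygen to one face (with the face that gives 5R,6S chosen by the catalyst enantiomer), both new stereocentres being set in one syn addition; the closest known reactions are the Shi epoxidation of tetrasubstituted aryl alkenes and of conjugated cis-dienes with this ketone type and the classical peracid 5,6-epoxidation of β-ring carotenoids and retinoids.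

Step 7
Reactants: 5 ε-C15 Wittig salt; 12 (5R,6S)-5,6-epoxy-5,6-dihydro-12'-apo-β-caroten-12'-al
Product: 15 (5R,6S,6'R)-5,6-epoxy-5,6-dihydro-β,ε-carotene, via ε-C15 ylide 13 (not isolated), via 11'Z-epoxycarotene 14 (not isolated)
Conditions: 5 (1.15 equiv), NaOMe (1.1 equiv), CH2Cl2/MeOH, 0 → 20 °C, Ar, dark; then n-heptane (trace Et3N), 80 °C, 2 h; crystallised from CH2Cl2/MeOH
Reagents that add atoms: none
Why: Wittig olefination between the conjugated ε-C15 ylide and the epoxy aldehyde under basic, acid-free conditions that a tetrasubstituted 5,6-epoxide tolerates; the new 11',12' bond is equilibrated thermally from the hindered Z form to E, and the three stereocentres (5R,6S from step 6, 6'R from step 1) are carried through unchanged because none of them is deprotonated or ionised.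

**Compound list**

1 | (±)-α-ionone, (3E)-4-(2,6,6-trimethylcyclohex-2-en-1-yl)but-3-en-2-one, racemic | CC1=CCCC(C)(C)C1/C=C/C(C)=O | starting material
2 | (R)-(+)-α-ionone, (3E)-4-[(1R)-2,6,6-trimethylcyclohex-2-en-1-yl]but-3-en-2-one | CC1=CCCC(C)(C)[C@H]1/C=C/C(C)=O | intermediate
3 | bromomagnesium alkoxide of 4 (not isolated) | CC1=CCCC(C)(C)[C@H]1/C=C/C(C)(O[Mg]Br)C=C | intermediate
4 | (6R)-vinyl-α-ionol, (1E)-3-methyl-1-[(1R)-2,6,6-trimethylcyclohex-2-en-1-yl]penta-1,4-dien-3-ol, both carbinol epimers | CC1=CCCC(C)(C)[C@H]1/C=C/C(C)(O)C=C | intermediate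
5 | ε-C15 Wittig salt, [(2E,4E)-3-methyl-5-[(1R)-2,6,6-trimethylcyclohex-2-en-1-yl]penta-2,4-dien-1-yl]triphenylphosphonium bromide | CC1=CCCC(C)(C)[C@H]1/C=C/C(C)=C/C[P+](c1ccccc1)(c1ccccc1)c1ccccc1.[Br-] | intermediate
6 | vinyl-β-ionol, (1E)-3-methyl-1-(2,6,6-trimethylcyclohex-1-en-1-yl)penta-1,4-dien-3-ol, racemic | CC1=C(/C=C/C(C)(O)C=C)C(C)(C)CCC1 | starting material
7 | β-C15 Wittig salt, [(2E,4E)-3-methyl-5-(2,6,6-trimethylcyclohex-1-en-1-yl)penta-2,4-dien-1-yl]triphenylphosphonium bromide | CC1=C(/C=C/C(C)=C/C[P+](c2ccccc2)(c2ccccc2)c2ccccc2)C(C)(C)CCC1.[Br-] | intermediate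
8 | C10 dialdehyde, (2E,4E,6E)-2,7-dimethylocta-2,4,6-trienedial | O=C/C(C)=C/C=C/C=C(C)/C=O | starting material
9 | β-C15 ylide, the triphenylphosphorane formed from 7 (not isolated) | CC1=C(/C=C/C(C)=C/C=P(c2ccccc2)(c2ccccc2)c2ccccc2)C(C)(C)CCC1 | intermediate
10 | (11Z)-12'-apo-β-caroten-12'-al, the 8Z isomer of 11 in tridecahexaenal numbering (not isolated) | CC1=C(/C=C/C(C)=C/C=C\C(C)=C\C=C\C=C(C)\C=O)C(C)(C)CCC1 | intermediate
11 | 12'-apo-β-caroten-12'-al, (2E,4E,6E,8E,10E,12E)-2,7,11-trimethyl-13-(2,6,6-trimethylcyclohex-1-en-1-yl)trideca-2,4,6,8,10,12-hexaenal | CC1=C(/C=C/C(C)=C/C=C/C(C)=C/C=C/C=C(C)/C=O)C(C)(C)CCC1 | intermediate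
12 | (5R,6S)-5,6-epoxy-5,6-dihydro-12'-apo-β-caroten-12'-al, (2E,4E,6E,8E,10E,12E)-2,7,11-trimethyl-13-[(1S,6R)-2,2,6-trimethyl-7-oxabicyclo[4.1.0]heptan-1-yl]trideca-2,4,6,8,10,12-hexaenal | O=C/C(C)=C/C=C/C=C(C)/C=C/C=C(C)/C=C/[C@@]12O[C@]1(C)CCCC2(C)C | intermediate
13 | ε-C15 ylide, the triphenylphosphorane formed from 5 (not isolated) | CC1=CCCC(C)(C)[C@H]1/C=C/C(C)=C/C=P(c1ccccc1)(c1ccccc1)c1ccccc1 | intermediate
14 | (11'Z,5R,6S,6'R)-5,6-epoxy-5,6-dihydro-β,ε-carotene (not isolated) | CC1=CCCC(C)(C)[C@H]1/C=C/C(C)=C/C=C\C(C)=C\C=C\C=C(C)\C=C\C=C(C)\C=C\[C@@]12O[C@]1(C)CCCC2(C)C | intermediate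
15 | (5R,6S,6'R)-5,6-epoxy-5,6-dihydro-β,ε-carotene (α-carotene 5,6-epoxide), all-E | CC1=CCCC(C)(C)[C@H]1/C=C/C(C)=C/C=C/C(C)=C/C=C/C=C(C)/C=C/C=C(C)/C=C/[C@@]12O[C@]1(C)CCCC2(C)C | target

**Step count and risks**

Total steps: 7. Longest linear sequence: 4 steps (steps 1, 2, 3, 7, or steps 4, 5, 6, 7).

Steps most likely to fail:

Step 6 (the proposed new epoxidation). The risks are:
- oxidation of the aldehyde by KHSO5;
- slow reaction at the hindered alkene next to the quaternary carbon;
- an ee too low to carry forward;
- a sense of induction that must be assigned by a test reaction (CD and rotation against the known 5R,6S series).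

A modest ee can be raised by recrystallising 12, since the ee of 12 becomes the diastereomeric purity of 15. The fallback uses known chemistry and sets out from 11. Classical Prilezhaev epoxidation with mCPBA/NaHCO3 in CH2Cl2 at −20 °C, which is selective for the ring 5,6 bond of β-end-group polyenes, gives the racemic epoxy aldehyde. This is 12 together with its mirror image, the (5S,6R)-epoxy aldehyde F1. Preparative chiral HPLC (amylose phase, hexane/iPrOH with 0.1% Et3N) separates the two, and the route is rejoined at 12.

Step 7 (final coupling on the acid-sensitive epoxide). The risks are rearrangement of the 5,6-epoxide to the 5,8-furanoid oxide by adventitious acid during coupling, heating or crystallisation, and incomplete Z to E equilibration. The fallback reverses the order of the last two operations and sets out from 5 and 11.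
- The ylide 13 is condensed with the epoxide-free aldehyde 11 under the same Wittig conditions.
- The crude product contains the hindered (11'Z)-β,ε-carotene F2, which is equilibrated by heating to the robust all-E hydrocarbon (6'R)-β,ε-carotene F3.
- The 5,6 bond of F3 is then epoxidised last with the buffered catalyst system of step 6 (ketone enantiomer giving the drawn configuration), stopped at partial conversion because the ε-ring 4',5' alkene is the main competitor. It is a trialkyl alkene without the π-contact the catalyst uses.
- This comes back to the route at 15, with no further operation on the epoxide.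

Step 3 (acidic salt formation on the chiral ε series). The risks are HBr-induced loss of H-6 (retro-type triene) or migration of the ring double bond into the β position, either of which destroys the ε-ring stereocentre, and formation of the 9Z salt. The fallback is an acid-free two-carbon homologation that sets out from 2.
- Horner–Wadsworth–Emmons reaction of 2 with triethyl phosphonoacetate and NaH in THF gives the ethyl dienoate F4; the 2E isomer is separated.
- Reduction with iBu2AlH in toluene at −78 °C gives the dienol F5.
- Appel bromination (CBr4, PPh3, CH2Cl2, 0 °C) gives the dienyl bromide F6.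
- F6 is quaternised with PPh3 in toluene at 20 °C, which comes back to the route at 5.

Further compounds
F1 | step 6 | (5S,6R)-5,6-epoxy-5,6-dihydro-12'-apo-β-caroten-12'-al (mirror image of 12) | O=C/C(C)=C/C=C/C=C(C)/C=C/C=C(C)/C=C/[C@]12O[C@@]1(C)CCCC2(C)C
F2 | step 7 | (11'Z,6'R)-β,ε-carotene | CC1=CCCC(C)(C)[C@H]1/C=C/C(C)=C/C=C\C(C)=C\C=C\C=C(C)\C=C\C=C(C)\C=C\C1=C(C)CCCC1(C)C
F3 | step 7 | (6'R)-β,ε-carotene ((6'R)-α-carotene), all-E | CC1=CCCC(C)(C)[C@H]1/C=C/C(C)=C/C=C/C(C)=C/C=C/C=C(C)/C=C/C=C(C)/C=C/C1=C(C)CCCC1(C)C
F4 | step 3 | ethyl (2E,4E)-3-methyl-5-[(1R)-2,6,6-trimethylcyclohex-2-en-1-yl]penta-2,4-dienoate | CC1=CCCC(C)(C)[C@H]1/C=C/C(C)=C/C(=O)OCC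
F5 | step 3 | (2E,4E)-3-methyl-5-[(1R)-2,6,6-trimethylcyclohex-2-en-1-yl]penta-2,4-dien-1-ol | CC1=CCCC(C)(C)[C@H]1/C=C/C(C)=C/CO
F6 | step 3 | (6R)-6-[(1E,3E)-5-bromo-3-methylpenta-1,3-dien-1-yl]-1,5,5-trimethylcyclohex-1-ene | CC1=CCCC(C)(C)[C@H]1/C=C/C(C)=C/CBr
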